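The numbers in the tables were computed with constants of no real substance; noise was put on by code.

The mole of solid reagent charged is my unit for the midnight flask: I ask how much left-handed product each one buys. The midnight flask is the one asked about, and the winter run shares its reagent and catalyst charges at a lower substrate charge.

| flask | left-handed substrate | right-handed substrate | solid reagent | free catalyst | remark | time |
|---|---|---|---|---|---|---|
| midnight | 0.47 M | 0.47 M | 0.94 M | 9.9 mM | the very flask that is asked about, followed so far |  |
| winter | 0.31 M | 0.31 M | 0.94 M | 9.9 mM | run made earlier |  |
| flask | 0.47 M | 0.47 M | 0.940 M | 9.9 mM |  | 8.0 d |

| run | time / h | left-handed product / % | left-handed substrate / % |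
|---|---|---|---|
| midnight | 15.0 | 41 | 6 |
| midnight | 40.0 | 47 | 3 |
| midnight | 72.0 | 47 | 2 |
| midnight | 120 | 51 | 6 |
| winter | 0.833 | 2 | 48 |
| winter | 2.00 | 12 | 41 |
| winter | 5.00 | 25 | 25 |
| winter | 10.0 | 43 | 9 |

(readings scatter by 2 percentage points)

- free catalyst is single-handed; left-handed substrate and right-handed substrate are mirror images of each other, charged as a racemate, each of them at the stated concentration
- solid reagent is a solid; its amount is given per volume of the solution
- left-handed product that was removed still counts
- at the start none of the solid reagent is in solution
- additions bring no volume worth counting

- south-east: at 8.0 d add left-handed substrate, 50.0% of the amount charged, then wait 8.0 d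
- south-west: at 8.0 d add free catalyst, 50.0% of the amount charged, then wait 8.0 d
- north: at 8.0 d take out 90% of the left-handed product then present, then wait 8.0 d
- east: change nothing and wait 8.0 d more

* left-handed product, in percent of the left-handed substrate and right-handed substrate together first charged, at 8.0 d
* what to do for the largest gain in left-handed product; "none" if nothing gains more than 2 percentage points (south-east / south-west / north / east / none)
* left-handed product present, with what was taken out counted in, in percent of the left-handed substrate and right-handed substrate together first charged, after south-west
* left-handed product present, with what was taken out counted in, in percent of the left-handed substrate and right-handed substrate together first charged, after north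

I build the midnight flask up by steps. In a first picture, left-handed substrate meets reagent one to one while right-handed substrate stands aside, so the ceiling of that picture is 50.0% of the charge, and the reagent charge is 2.00 times the left-handed substrate charge.

Next comes the rate. In the winter run, left-handed substrate falls from 25% to 9% between 5.00 h and 10.0 h, which reads as a first-order constant k of 0.204 h⁻¹. Applied to the midnight flask from its 6% at 15.0 h, that k leaves 0.0366% at 40.0 h.

But the midnight readings of left-handed substrate from 40.0 h on average 3.67%, against a scatter of 2 percentage points per reading, so I read that flask as stalling with substrate on hand. I put this back into the first answer: ceiling minus residue gives 46.3%. In my unit that is 0.463, the reagent yield Y, moles of left-handed product per mole of solid reagent charged.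

The remaining 53.7% of the reagent is not traced by anything I read, and right-handed substrate goes unread. So I commit to 46.3% for now and back no addition.

The forecast gives 48% at 8.0 d, 48.5% after south-west and 51% after north, and it chooses south-east, saying "I therefore read the plateau as an equilibrium". It differs from my reckoning on the level and on the choice.

The simulation gives 46.5%, with 46.5% after south-west and 46.5% after north. The best choice is none, and south-east gains 0 points. The forecast's numbers fall within tolerance; its choice is wrong.

    free catalyst + left-handed substrate ⇌ catalyst intermediate A (K = 3.00 L mol⁻¹, k = 370 L mol⁻¹ h⁻¹)
    free catalyst + right-handed substrate ⇌ catalyst intermediate B (K = 6.30 L mol⁻¹, k = 1100 L mol⁻¹ h⁻¹)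
    coupling partner + catalyst intermediate A → free catalyst + left-handed product (k = 360 L mol⁻¹ h⁻¹)
    coupling partner + catalyst intermediate B → free catalyst + right-handed product (k = 32.0 L mol⁻¹ h⁻¹)
    coupling partner + free catalyst → spent catalyst (k = 0.230 L mol⁻¹ h⁻¹)
    2 coupling partner → homo dimer (k = 2.40 L mol⁻¹ h⁻¹)
    solid reagent ⇌ coupling partner, rate k7*(cs7 - [coupling partner]) while solid is left; crystals form when [coupling partner] > cs7 (solubility = 0.150 M, k = 0.660 h⁻¹)

In the midnight flask Y comes to 0.465, with solid reagent at 0% and coupling partner at 0 M at 192 h, while homo dimer holds 31.8% of the reagent charge and right-handed product 21.6%, coupling partner having gone 2.6 times as fast through catalyst intermediate A as through catalyst intermediate B at 7.21 h. In the neighbouring flask with 0.0040 M of free catalyst, Y is 0.356, solid reagent stands at 0%, and homo dimer holds 52.4% of the reagent charge.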